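## The problem

The target (12) is a 2-hydroxy-1,4-naphthoquinone. The numbering used for all intermediates is: C1 and C4 are the ring B carbonyl carbons, C2 carries the hydroxyl, C3 carries the (2S)-2-acetoxypropyl chain, and ring A (fused at C4a/C8a) has methoxy groups at C5, C6 and C8 and its only hydrogen at C7. The main difficulty is regiochemical: rings A and B are both unsymmetrical, and the C2 hydroxyl must sit on the C8a/C8 side while the chain sits on the C4a/C5 side. Once the quinone exists its two carbonyls are nearly equivalent, so this relation has to be fixed while ring B is built. There is one stereocentre, the carbinol carbon of the chain; a CH2 group separates it from the flat core, so the core cannot set it and it can direct nothing. It is best bought, and the route then only has to avoid ionisation or displacement at that carbon. The fragile groups are these: the secondary acetate (hydroxide, hydroperoxide, and E1cB loss, because the C3 CH2 is vinylogously acidic in a quinone); the hydroxyquinone (an acidic vinylogous acid that ring-contracts in alkali); the peri methyl ethers at C5 and C8; and the C5/C8 para-dimethoxy pair, which strong one-electron oxidants can turn into a second quinone. The enabling feature is that C8a carries ring B carbon C1 while its ring A neighbour C8 is blocked by OMe. An aryl unit with a carbene carbon (C1) on C8a can therefore close only onto C4a. C2 (with its hydroxyl deferred) and C3 with the chain are then the two carbons of a terminal alkyne, and C4 is one carbonyl carbon, that is, CO. The C2 hydroxyl can be deferred because, in the quinone that lacks it, C2–H is the only unsubstituted enedione position and so the only site for nucleophilic oxygenation.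

## Retrosynthesis

**12 from 11.** No skeletal bond is cut; the C2 hydroxyl is traced back to the oxygen of a C2–C3 oxirane (11), which isomerises to the hydroxyquinone under acid. The neighbouring option, acetylation as the last step, would have to distinguish a secondary alcohol from the acidic quinone hydroxyl and would need a protecting group on the chain. Going through 11 keeps the acetate in place from the start. The forward reaction must open the oxirane at C3 and remove the C2 proton without disturbing the ester or the carbinol centre.

**11 from 10.** The two C–O bonds of the oxirane are cut, giving quinone 10 with hydrogen at C2. Nucleophilic epoxidation is preferred over acetoxylation or halogenation and hydrolysis because it is one mild step and can only occur at the C2=C3 bond. No facial control is needed, since both new stereocentres disappear again on the way to 12.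

**10 from 9.** The C1 carbonyl is traced to a C1 methyl ether and the C4 carbonyl to a free C4 phenol, that is, to the 4-methoxy-1-naphthol 9. A precursor with both oxygens etherified would need an oxidative demethylation that could not tell ring B from the C5/C8 pair of ring A. With the one free hydroxyl in ring B, a mild two-electron oxidant touches ring B only.

**9 from 7 and 2.** This is the key disconnection: C1–C2, C3–C4 and C4–C4a are cut. Ring B becomes the sum of the carbene carbon of aryl complex 7 (C1, already on C8a), the two carbons of terminal alkyne 2 (C2–H and C3 with the chain) and one carbonyl ligand of 7 (C4). Against the other ways of dividing ring B (see the next section), this cut forms three bonds and the ring in one operation. Its regiochemistry rests on two structural facts: a terminal alkyne places its substituent next to the CO-derived carbon, and the aryl group has only one free ortho position. The precursors are far simpler: an aryl carbene complex with no stereochemistry and a five-carbon alkyne that carries the stereocentre and the acetate. The forward reaction must tolerate the ester.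

**7 from 3 and 4.** The C1–C8a bond and the O–CH3 bond of the carbene are cut. Aryllithium 5, from commercial bromide 3, adds to a carbonyl ligand of Cr(CO)6 (4) to give acylate 6, which is O-methylated. Bromide 3 has exactly the required pattern: bromine at the future C8a, hydrogen at the future C4a, and methoxy groups at the future C5, C6 and C8.

**2 from 1.** The acyl C–O bond is cut; alkynol 1 supplies the (S) centre from the chiral pool. The acetate is put on first, instead of a silyl ether, because it is the group the target needs. No protecting-group exchange follows, and no free secondary alcohol is ever present beside the oxirane or the quinone, where it could cyclise.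

## Roads not taken

**Alternative 1: ring A by Diels–Alder addition of a Birch-type diene.** The cut is C4a–C5 and C8–C8a. In the forward step 1,2,4-trimethoxycyclohexa-1,3-diene (A2) would add to the unsubstituted double bond of 2-methoxy-3-[(2S)-2-(tert-butyldimethylsilyloxy)propyl]benzoquinone (A3). Enolisation and thermal extrusion of the two-carbon bridge (Alder–Rickert) would then give naphthalene-1,4-diol A1.
- Merits: it needs no stoichiometric transition metal, the C2 oxygen is present from the start as a methyl ether, and all three ring A oxygens arrive together. On the first two points it is better than the chosen plan.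
- Weak points: both partners are unsymmetrical. The orientation depends on a modest electronic difference between the two quinone carbonyls and between two diene termini that both carry oxygen. Both new bonds form at fully substituted, methoxy-bearing carbons, so the addition should be slow. A2 is available only as a labile mixture of diene isomers. A3 needs its own synthesis, in which the chiral chain is attached to a quinone. After A1, oxidation, cleavage of the C2 methyl ether and a silyl-to-acetate exchange remain.
- Comparison: the chosen plan uses chromium in stoichiometric amount and spends two steps on the C2 oxygen. In return its regiochemistry is structurally enforced, both partners come from commercial materials in one step each, and the sequence is shorter.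

**Alternative 2: aryne acyl-alkylation, Dieckmann closure and aerobic oxidation.** The cuts are C8a–C1 and C4a–C4, then C2–C3. CsF would release the aryne from 3,4,6-trimethoxy-2-(trimethylsilyl)phenyl triflate (A5), and the aryne would insert into the bond between the α-carbon and the ketone carbon of β-ketoester A6. NaOMe would close ring B by attack of C3 on the ester carbon C2, and air would oxidise C1 to give the silyl-protected hydroxyquinone A4.
- Merits: this is the most convergent of the four plans. It delivers the full oxidation pattern of ring B, C2 hydroxyl included, in one flask. In step economy at the quinone stage it is clearly better than the chosen plan, which needs steps 4 to 6 for the same result.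
- Weak points: the two aryne carbons are each flanked by a methoxy group (C5 and C8), and only the remote C6 methoxy group tells them apart. The sense of insertion is therefore weakly biased, and the wrong sense gives the isomer in which hydroxyl and chain have changed places, a compound very similar to the right one. A5 is a benzene with six different substituents and needs a long preparation. A6 must also be made. A silyl-to-acetate exchange next to the acidic quinone hydroxyl is still required.
- Comparison: the chosen plan pays with two extra steps and with chromium. It gains a ring fusion that cannot go wrong and an aryl partner that is a catalogue bromide.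

**Alternative 3: one-carbon insertion into an indane-1,2-dione.** The cuts are C2–C3 and C3–C4. The chiral diazoalkane A9 would add, under Sc(OTf)3 catalysis, to the C2 carbonyl of 4,6,7-trimethoxyindane-1,2-dione (A8). Migration of the acyl carbon C4 as the diazo group leaves would enlarge the five-membered ring to the naphthalene-1,3-diol A7, and C1 would be oxidised afterwards.
- Merits: the relation between ring A and ring B is fixed in A8, so there is no ring-fusion ambiguity. The C2 oxygen is in place and the Lewis acid is catalytic. In ring A regiocontrol this plan is the equal of the chosen one.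
- Weak points: A9 is a non-stabilised, functionalised diazoalkane, hazardous to prepare and handle. A8 has two carbonyls and two groups that can migrate (the acyl carbon C4 or the benzylic carbon C1), so the site of addition and the migrating group are not secured. Epoxide formation and double homologation compete. A8 takes several steps from an indanone.
- Comparison: the chosen plan sets against the built-in C2 oxygen of A7 the stability and availability of its fragments and a key step whose selectivity is predictable from the substrate alone.

Key step: step 3

## Route

Assumption: (S)-pent-4-yn-2-ol (1) is treated as a purchasable, enantiomerically pure compound.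

Step 1
Reactants: 1 (S)-pent-4-yn-2-ol
Product: 2 (S)-pent-4-yn-2-yl acetate
Conditions: Ac2O, pyridine, DMAP (cat.), CH2Cl2, 0 °C → rt
Reagents that add atoms: acetic anhydride, CC(=O)OC(C)=O
Why: DMAP-catalysed O-acetylation (nucleophilic acyl substitution) of a secondary alcohol; the C–O bond of the stereocentre is not touched, so the (S) configuration of 1 is carried into 2, and the ester installed is the one the target needs.

Step 2
Reactants: 3 1-bromo-2,4,5-trimethoxybenzene; 4 chromium hexacarbonyl Cr(CO)6
Product: 7 pentacarbonyl[methoxy(2,4,5-trimethoxyphenyl)methylidene]chromium, via 2,4,5-trimethoxyphenyllithium 5 (not isolated), via lithium acylate Li[(CO)5CrC(O)Ar] 6 (not isolated)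
Conditions: n-BuLi, THF, −78 °C; Cr(CO)6, −78 °C → rt; solvent switch; Me3OBF4, CH2Cl2, 0 °C → rt
Reagents that add atoms: trimethyloxonium tetrafluoroborate, C[O+](C)C.F[B-](F)(F)F
Why: Fischer carbene synthesis: bromine–lithium exchange gives 5, which adds to a carbonyl ligand of Cr(CO)6 to give acylate 6, and O-methylation by the hard oxonium salt gives the methoxycarbene complex of zerovalent chromium; ortho-methoxyaryl complexes of this kind are routinely made this way.

Step 3
Reactants: 7 pentacarbonyl[methoxy(2,4,5-trimethoxyphenyl)methylidene]chromium; 2 (S)-pent-4-yn-2-yl acetate
Product: 9 (2S)-1-(1-hydroxy-4,5,7,8-tetramethoxynaphthalen-2-yl)propan-2-yl acetate, via naphthol complex (CO)3Cr(η6-arene) 8 (not isolated)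
Conditions: THF (degassed), 50 °C, Ar; then air, light, Et2O, rt
Reagents that add atoms: none
Why: Dötz benzannulation: loss of one CO from the carbene complex of zerovalent chromium (helped by the ortho methoxy group, which can chelate the metal) lets alkyne 2 coordinate and insert into the Cr=C bond, forming C1–C2. Insertion of a CO ligand into the resulting vinylcarbene forms C3–C4 and gives a chromium-bound vinylketene. Ring B then closes by a thermal 6π electrocyclisation of the aryl–vinyl–ketene triene, which forms C4–C4a as a six-membered ring, and tautomerisation of the cyclohexadienone gives the Cr(CO)3-bound naphthol 8, from which air and light release 9. The closest known reaction type is the benzannulation of ortho-methoxyaryl(methoxy)carbene complexes of chromium with terminal alkyl alkynes to 2-alkyl-4-methoxy-1-naphthols. No stereocentre is formed; the (S) carbinol centre of 2 lies two atoms from the alkyne, carries no activating group and is untouched under neutral conditions at 50 °C. The step needs the chain-bearing alkyne carbon to end next to the CO-derived carbon C4: a terminal alkyne inserts with its unsubstituted carbon bonded to the crowded carbene carbon, so the chain arrives at C3. It needs closure onto C4a only: of the two ortho positions of the aryl group the other one (C8) carries OMe, so no second ring fusion is possible. It needs CO insertion to outrun indene, cyclobutenone and two-alkyne pathways, for which the donor solvent THF, moderate temperature and a slight excess of the alkyl alkyne are the established choices.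

Step 4
Reactants: 9 (2S)-1-(1-hydroxy-4,5,7,8-tetramethoxynaphthalen-2-yl)propan-2-yl acetate
Product: 10 2-[(2S)-2-acetoxypropyl]-5,7,8-trimethoxynaphthalene-1,4-dione
Conditions: PhI(OAc)2, MeCN/H2O (3:1), 0 °C
Reagents that add atoms: water, O
Why: Oxidation of a para-methoxyphenol by a trivalent iodine reagent: ligand exchange at iodine, loss of PhI, attack of water at the methoxy-bearing carbon C1 and collapse of the hemiketal with loss of methanol give the 1,4-quinone; ring A has no free hydroxyl and should stay intact, so the C5/C8 para-dimethoxy pair survives a step in which a one-electron oxidant might not discriminate.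

Step 5
Reactants: 10 2-[(2S)-2-acetoxypropyl]-5,7,8-trimethoxynaphthalene-1,4-dione
Product: 11 1a-[(2S)-2-acetoxypropyl]-3,4,6-trimethoxy-1a,7a-dihydronaphtho[2,3-b]oxirene-2,7-dione (both cis-oxirane diastereomers, carried on together)
Conditions: 30% aq. H2O2, Na2CO3, THF/H2O, 0 °C, short reaction time
Reagents that add atoms: hydrogen peroxide, OO
Why: Weitz–Scheffer nucleophilic epoxidation: hydroperoxide anion adds to the electron-poor C2=C3 bond at the unsubstituted carbon C2 and the enolate closes on oxygen with loss of hydroxide; the oxirane is necessarily cis-fused, the remote (S) centre gives no facial bias, and none is needed because C2 and C3 become sp2 again in step 6.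

Step 6
Reactants: 11 1a-[(2S)-2-acetoxypropyl]-3,4,6-trimethoxy-1a,7a-dihydronaphtho[2,3-b]oxirene-2,7-dione
Product: 12 2-hydroxy-5,6,8-trimethoxy-3-[(2S)-2-acetoxypropyl]naphthalene-1,4-dione (CNP0321270.1)
Conditions: conc. H2SO4, 0 °C, 10 min; then ice/H2O
Reagents that add atoms: none
Why: Acid-mediated isomerisation of a 2,3-epoxy-2,3-dihydro-1,4-naphthoquinone to the 2-hydroxy-1,4-naphthoquinone: the protonated oxirane opens at the tertiary carbon C3 and loss of the C2 proton gives the enol, which is the hydroxyquinone, so both diastereomers of 11 converge; in cold acid the ester and the aryl ketone carbonyls are only protonated, which also deactivates ring A toward sulfonation, and the carbinol centre takes no part.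

## Compound list

1 | (S)-pent-4-yn-2-ol | C#CC[C@H](C)O | starting material
2 | (S)-pent-4-yn-2-yl acetate | C#CC[C@H](C)OC(C)=O | intermediate
3 | 1-bromo-2,4,5-trimethoxybenzene | COc1cc(OC)c(Br)cc1OC | starting material
4 | chromium hexacarbonyl, Cr(CO)6 | O=C=[Cr](=C=O)(=C=O)(=C=O)(=C=O)=C=O | starting material
5 | 2,4,5-trimethoxyphenyllithium (not isolated) | [Li]c1cc(OC)c(OC)cc1OC | intermediate
6 | lithium pentacarbonyl[oxido(2,4,5-trimethoxyphenyl)methylidene]chromate, Li[(CO)5CrC(O)Ar] (not isolated) | [Li+].[O-]C(=[Cr](=C=O)(=C=O)(=C=O)(=C=O)=C=O)c1cc(OC)c(OC)cc1OC | intermediate
7 | pentacarbonyl[methoxy(2,4,5-trimethoxyphenyl)methylidene]chromium, (CO)5Cr=C(OMe)Ar | COC(=[Cr](=C=O)(=C=O)(=C=O)(=C=O)=C=O)c1cc(OC)c(OC)cc1OC | intermediate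
8 | tricarbonyl(η6-naphthol 9)chromium, (CO)3Cr(η6-arene), chromium on the new ring B (not isolated; written as two parts, η6 bonding not drawn) | COc1cc(OC)c2c(OC)cc(C[C@H](C)OC(C)=O)c(O)c2c1OC.O=C=[Cr](=C=O)=C=O | intermediate
9 | (2S)-1-(1-hydroxy-4,5,7,8-tetramethoxynaphthalen-2-yl)propan-2-yl acetate (target numbering: OH at C4, chain at C3, H at C2, OMe at C1) | COc1cc(OC)c2c(OC)cc(C[C@H](C)OC(C)=O)c(O)c2c1OC | intermediate
10 | 2-[(2S)-2-acetoxypropyl]-5,7,8-trimethoxynaphthalene-1,4-dione (target numbering: chain at C3, H at C2) | COc1cc(OC)c2c(c1OC)C(=O)C(C[C@H](C)OC(C)=O)=CC2=O | intermediate
11 | 1a-[(2S)-2-acetoxypropyl]-3,4,6-trimethoxy-1a,7a-dihydronaphtho[2,3-b]oxirene-2,7-dione, cis-fused oxirane, both configurations at C1a/C7a, chain (S) | COc1cc(OC)c2c(c1OC)C(=O)C1(C[C@H](C)OC(C)=O)OC1C2=O | intermediate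
12 | 2-hydroxy-5,6,8-trimethoxy-3-[(2S)-2-acetoxypropyl]naphthalene-1,4-dione | COc1cc(OC)c2c(c1OC)C(=O)C(C[C@H](C)OC(C)=O)=C(O)C2=O | target

## Step count and least certain steps

Total: 6 steps. Longest linear sequence: 5 steps (3 → 7 → 9 → 10 → 11 → 12; the branch from 1 through 2 is equally long).

**Step 3 (key step).**
- What may go wrong: oxidative degradation of the very electron-rich naphthol during aerobic decomplexation and chromatography is the most likely loss. The donor-rich aryl group may also slow CO insertion and divert the vinylcarbene toward indene or cyclobutenone products. The ester carbonyl may intercept the ketene.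
- Fallback (from 1 and 7, back at 10): the oxygen is carried as a silyl ether and the naphthol is never handled. Alcohol 1 is silylated (TBSCl, imidazole, DMF) to (S)-tert-butyldimethyl(pent-4-yn-2-yloxy)silane F1. F1 and complex 7 are heated in THF as in step 3. The crude 2-[(2S)-2-(tert-butyldimethylsilyloxy)propyl]-4,5,7,8-tetramethoxynaphthalen-1-ol F2 is oxidised at once with PhI(OAc)2 in aqueous MeCN to 2-[(2S)-2-(tert-butyldimethylsilyloxy)propyl]-5,7,8-trimethoxynaphthalene-1,4-dione F3. HF·pyridine in THF then frees 2-[(2S)-2-hydroxypropyl]-5,7,8-trimethoxynaphthalene-1,4-dione F4, and Ac2O/pyridine returns the route to quinone 10.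

**Step 5.**
- What may go wrong: attack of hydroperoxide or hydroxide on the acetate; base-induced loss of acetic acid through the dienolate formed at the C3 CH2 group; oxidative cleavage of the enedione by excess peroxide.
- Fallback (from 10, back at 12): Thiele–Winter acetoxylation, which is acidic and anhydrous and therefore safe for the ester. Ac2O with catalytic H2SO4 should add acetate at C2, the only free quinone position, and acetylate the hydroquinone, giving (2S)-1-(1,3,4-triacetoxy-5,7,8-trimethoxynaphthalen-2-yl)propan-2-yl acetate F5. The three aryl acetates are far more labile than the alkyl acetate and are removed with NH4OAc in aqueous MeOH under air, in which the hydroxyhydroquinone oxidises to 12.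

**Step 6.**
- What may go wrong: ionisation or neighbouring-group displacement at the carbinol carbon in concentrated acid, with loss of configuration or closure of the C2 oxygen onto the chain to a dihydrofuran; loss of the ester on quenching; cleavage of a peri methyl ether; acyl shift with ring contraction instead of proton loss.
- Fallback (from 11, back at 12): the oxirane is opened under acetylating conditions of low acidity. Ac2O with a catalytic amount of H2SO4 at 0 °C, then NaOAc, should give, by acetolysis at C2 and elimination of acetic acid across C2–C3, the enol acetate (2S)-1-(3-acetoxy-5,7,8-trimethoxy-1,4-dioxo-1,4-dihydronaphthalen-2-yl)propan-2-yl acetate F6. Its quinonyl acetate is a vinylogous anhydride and should be removed selectively by NaHCO3 in MeOH at 0 °C, leaving the alkyl acetate and giving 12.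

## Further compounds

F1 | step 3 | (S)-tert-butyldimethyl(pent-4-yn-2-yloxy)silane | C#CC[C@H](C)O[Si](C)(C)C(C)(C)C
F2 | step 3 | 2-[(2S)-2-(tert-butyldimethylsilyloxy)propyl]-4,5,7,8-tetramethoxynaphthalen-1-ol | COc1cc(OC)c2c(OC)cc(C[C@H](C)O[Si](C)(C)C(C)(C)C)c(O)c2c1OC
F3 | step 3 | 2-[(2S)-2-(tert-butyldimethylsilyloxy)propyl]-5,7,8-trimethoxynaphthalene-1,4-dione | COc1cc(OC)c2c(c1OC)C(=O)C(C[C@H](C)O[Si](C)(C)C(C)(C)C)=CC2=O
F4 | step 3 | 2-[(2S)-2-hydroxypropyl]-5,7,8-trimethoxynaphthalene-1,4-dione | COc1cc(OC)c2c(c1OC)C(=O)C(C[C@H](C)O)=CC2=O
F5 | step 5 | (2S)-1-(1,3,4-triacetoxy-5,7,8-trimethoxynaphthalen-2-yl)propan-2-yl acetate | COc1cc(OC)c2c(OC(C)=O)c(OC(C)=O)c(C[C@H](C)OC(C)=O)c(OC(C)=O)c2c1OC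
F6 | step 6 | (2S)-1-(3-acetoxy-5,7,8-trimethoxy-1,4-dioxo-1,4-dihydronaphthalen-2-yl)propan-2-yl acetate | COc1cc(OC)c2c(c1OC)C(=O)C(C[C@H](C)OC(C)=O)=C(OC(C)=O)C2=O
A1 | alternative 1 | 2,5,6,8-tetramethoxy-3-[(2S)-2-(tert-butyldimethylsilyloxy)propyl]naphthalene-1,4-diol | COc1cc(OC)c2c(O)c(OC)c(C[C@H](C)O[Si](C)(C)C(C)(C)C)c(O)c2c1OC
A2 | alternative 1 | 1,2,4-trimethoxycyclohexa-1,3-diene | COC1=C(OC)C=C(OC)CC1
A3 | alternative 1 | 2-methoxy-3-[(2S)-2-(tert-butyldimethylsilyloxy)propyl]cyclohexa-2,5-diene-1,4-dione | COC1=C(C[C@H](C)O[Si](C)(C)C(C)(C)C)C(=O)C=CC1=O
A4 | alternative 2 | 2-hydroxy-5,6,8-trimethoxy-3-[(2S)-2-(tert-butyldimethylsilyloxy)propyl]naphthalene-1,4-dione | COc1cc(OC)c2c(c1OC)C(=O)C(C[C@H](C)O[Si](C)(C)C(C)(C)C)=C(O)C2=O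
A5 | alternative 2 | 3,4,6-trimethoxy-2-(trimethylsilyl)phenyl trifluoromethanesulfonate | COc1cc(OC)c(OC)c([Si](C)(C)C)c1OS(=O)(=O)C(F)(F)F
A6 | alternative 2 | methyl (6S)-6-(tert-butyldimethylsilyloxy)-3-oxoheptanoate | COC(=O)CC(=O)CC[C@H](C)O[Si](C)(C)C(C)(C)C
A7 | alternative 3 | 5,7,8-trimethoxy-2-[(2S)-2-(tert-butyldimethylsilyloxy)propyl]naphthalene-1,3-diol | COc1cc(OC)c2cc(O)c(C[C@H](C)O[Si](C)(C)C(C)(C)C)c(O)c2c1OC
A8 | alternative 3 | 4,6,7-trimethoxyindane-1,2-dione | COc1cc(OC)c2c(c1OC)C(=O)C(=O)C2
A9 | alternative 3 | tert-butyl{[(2S)-4-diazobutan-2-yl]oxy}dimethylsilane | [N-]=[N+]=CC[C@H](C)O[Si](C)(C)C(C)(C)C
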